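**Plan**

- The retrosynthesis cuts three bonds of the γ-pyranone ring at once: C4–C4a, C3–C4 and O1–C2. This gives an iodophloroglucinol triacetate, carbon monoxide (C4 and its oxygen) and 1-tricosyne (C3, C2 and the C21 chain).
- The feature that allows this: C4 is a carbonyl carbon held between aryl carbon C4a and the C3=C2 enol-ether unit, so the pyranone ring is a cyclised aryl alkynyl ketone. C4a lies between two equivalent oxygen-bearing carbons (C5 and C8a) of a phloroglucinol ring, so ring closure has no regiochemical choice.
- Forward, the chain piece comes from 1-docosanol by oxidation and one-carbon homologation; the even C22 alcohol supplies C2 and the odd C21 chain, and the reagent supplies C3.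
- The aryl piece comes from phloroglucinol by mono-iodination (only one mono-iodide is possible) and acetylation.
- The pyranone ring is formed last in a Pd-catalysed three-component carbonylative annulation; the amine in that step also removes the acetates, so the target forms directly.
- Stereochemistry: the target has no stereocentre and no stereogenic double bond, so nothing has to be set.

Key step: step 5

Remark: the SMILES is achiral, so the request for a single enantiomer is met trivially; the side chain is read as n-henicosyl (21 carbons).

**Route**

Step 1
Reactants: 1 1-docosanol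
Product: 2 docosanal
Conditions: TEMPO (10 mol %), PhI(OAc)2 (1.1 equiv), CH2Cl2, 30 °C
Reagents that add atoms: none
Why: TEMPO/PhI(OAc)2 (oxoammonium) oxidation of a primary alcohol should stop cleanly at the aldehyde, and the substrate has no other functional group.

Step 2
Reactants: 2 docosanal
Product: 4 1-tricosyne, via 1-diazotricos-1-ene 3 (not isolated)
Conditions: Ohira–Bestmann reagent (1.3 equiv), K2CO3 (2 equiv), MeOH–THF (1:1), 0 °C to rt
Reagents that add atoms: dimethyl (1-diazo-2-oxopropyl)phosphonate (Ohira–Bestmann reagent), COP(=O)(OC)C(=[N+]=[N-])C(C)=O
Why: Ohira–Bestmann (Seyferth–Gilbert) homologation, in which methanolysis of the reagent gives the diazomethylphosphonate anion, Horner–Wadsworth–Emmons-type olefination gives diazoalkene 3, and loss of N2 with a 1,2-hydrogen shift should give the terminal alkyne with exactly one added carbon.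

Step 3
Reactants: 5 phloroglucinol (benzene-1,3,5-triol)
Product: 6 2-iodobenzene-1,3,5-triol
Conditions: I2 (1.0 equiv), NaHCO3 (1.1 equiv), THF–H2O (1:1), 0 °C to rt
Reagents that add atoms: iodine, II
Why: Electrophilic aromatic iodination of a highly activated ring whose three CH positions are equivalent, so only one mono-iodide can form, with one equivalent of iodine at low temperature under bicarbonate buffering to limit poly-iodination.

Step 4
Reactants: 6 2-iodobenzene-1,3,5-triol
Product: 7 2-iodobenzene-1,3,5-triyl triacetate
Conditions: Ac2O (4 equiv), pyridine, DMAP (5 mol %), CH2Cl2, 0 °C to rt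
Reagents that add atoms: acetic anhydride, CC(=O)OC(C)=O
Why: DMAP-catalysed O-acetylation should turn the oxidation-sensitive triol into a stable, less electron-rich aryl iodide whose acetates the amine of the key step removes.

Step 5
Reactants: 7 2-iodobenzene-1,3,5-triyl triacetate; 8 carbon monoxide; 4 1-tricosyne
Product: 11 5,7-dihydroxy-2-henicosyl-4H-chromen-4-one, via ynone triacetate 9 (not isolated), via enaminone triol 10 (not isolated)
Conditions: PdCl2(PPh3)2 (5 mol %), dppp (5 mol %), thiourea (5 mol %), Et2NH (10 equiv), CO (1 atm), DMF–THF (1:1), 45 °C
Reagents that add atoms: none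
Why: Pd-catalysed carbonylative Sonogashira coupling–annulation, the known three-component chromone synthesis from o-iodophenol acetates, CO and terminal alkynes: Pd(0) inserts into the C–I bond of 7, CO insertion gives the aroyl–Pd species (C4–C4a), and amine-assisted alkynyl transfer with reductive elimination gives ynone 9 (C3–C4). Et2NH then cleaves the three aryl acetates and adds to the ynone to give enaminone 10, whose ortho phenol oxygen attacks the amine-bearing carbon and expels Et2NH, so the pyranone ring closes by O1–C2 bond formation in a 6-endo addition–elimination. No stereocentre is formed. Carbonylative coupling should win over direct coupling because the system is copper-free and CO-saturated and the aryl–Pd carbon flanked by two ortho oxygens inserts CO readily, while the same two ortho groups shield the aroyl carbon from amide formation with Et2NH. Chromone is expected over aurone because in 10 only the β-carbon is electrophilic, which excludes 5-exo closure. No regioisomer can form because both oxygens ortho to the new ketone are equivalent, and the two that remain become the 5-OH and 7-OH of 11.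

**Compound list**

1 | 1-docosanol | CCCCCCCCCCCCCCCCCCCCCCO | starting material
2 | docosanal | CCCCCCCCCCCCCCCCCCCCCC=O | intermediate
3 | 1-diazotricos-1-ene | CCCCCCCCCCCCCCCCCCCCCC=C=[N+]=[N-] | intermediate (not isolated)
4 | 1-tricosyne | CCCCCCCCCCCCCCCCCCCCCC#C | intermediate
5 | phloroglucinol (benzene-1,3,5-triol) | Oc1cc(O)cc(O)c1 | starting material
6 | 2-iodobenzene-1,3,5-triol | Oc1cc(O)c(I)c(O)c1 | intermediate
7 | 2-iodobenzene-1,3,5-triyl triacetate | CC(=O)Oc1cc(OC(C)=O)c(I)c(OC(C)=O)c1 | intermediate
8 | carbon monoxide | [C-]#[O+] | starting material
9 | 2-(tetracos-2-ynoyl)benzene-1,3,5-triyl triacetate (ynone triacetate) | CCCCCCCCCCCCCCCCCCCCCC#CC(=O)c1c(OC(C)=O)cc(OC(C)=O)cc1OC(C)=O | intermediate (not isolated)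
10 | (E)-3-(diethylamino)-1-(2,4,6-trihydroxyphenyl)tetracos-2-en-1-one (enaminone triol) | CCCCCCCCCCCCCCCCCCCCC/C(=C\C(=O)c1c(O)cc(O)cc1O)N(CC)CC | intermediate (not isolated)
11 | 5,7-dihydroxy-2-henicosyl-4H-chromen-4-one | CCCCCCCCCCCCCCCCCCCCCc1cc(=O)c2c(O)cc(O)cc2o1 | target

**Step count and risks**

Total steps: 5. Longest linear sequence: 3 (steps 1, 2, 5 or steps 3, 4, 5).

Steps most likely to fail:

1. Step 5. Alkynyl transfer may occur before CO insertion, giving direct coupling and then 5-endo closure to a benzofuran. Et2NH may intercept the aroyl–Pd intermediate. Early deacetylation may be followed by protodeiodination of the very electron-rich ring. The fallback sets out from 4 and returns at 11, joining the ring carbons stepwise without CO or palladium. Alkyne 4 is deprotonated with n-BuLi (THF, –78 °C) and added to commercial 2,4,6-trimethoxybenzaldehyde, which should give (±)-1-(2,4,6-trimethoxyphenyl)tetracos-2-yn-1-ol F1, a racemate whose carbinol centre is erased in the next operation. MnO2 (CH2Cl2, rt) should oxidise it to 1-(2,4,6-trimethoxyphenyl)tetracos-2-yn-1-one F2. Excess BBr3 (CH2Cl2, –78 °C to rt) should then cleave the chelated ortho methyl ether first, let the freed oxygen close 6-endo onto the Lewis-acid-activated ynone, and remove the other two methyl groups to give 11.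

2. Step 3. The mono-iodide is still strongly activated, so iodination may run on to di- and tri-iodides, and the iodotriol may lose iodine or oxidise during isolation. The fallback sets out from 5 and returns at 6, replacing electrophilic substitution by directed metalation. Phloroglucinol 5 with NaH and MOMCl (DMF, 0 °C) should give 1,3,5-tris(methoxymethoxy)benzene F3. n-BuLi (THF, 0 °C) should lithiate the position between two OMOM groups, and an iodine quench should give 2-iodo-1,3,5-tris(methoxymethoxy)benzene F4 as the only possible mono-iodide. Brief HCl in MeOH at rt should remove the acetals to give 6, which is carried crude into step 4.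

3. Step 2. The waxy aldehyde is poorly soluble in methanol, so conversion may stall, and the carbonate base may cause aldol self-condensation of the enolisable aldehyde. The fallback sets out from 2 and returns at 4 by a Corey–Fuchs sequence in aprotic solvents. Aldehyde 2 with CBr4 and PPh3 (CH2Cl2, 0 °C) should give 1,1-dibromotricos-1-ene F5. n-BuLi (2.2 equiv, THF, –78 °C to rt) followed by a water quench should give 4 by bromine–lithium exchange and Fritsch–Buttenberg–Wiechell rearrangement.

**Further compounds**

F1 | step 5 | (±)-1-(2,4,6-trimethoxyphenyl)tetracos-2-yn-1-ol (racemate) | CCCCCCCCCCCCCCCCCCCCCC#CC(O)c1c(OC)cc(OC)cc1OC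
F2 | step 5 | 1-(2,4,6-trimethoxyphenyl)tetracos-2-yn-1-one | CCCCCCCCCCCCCCCCCCCCCC#CC(=O)c1c(OC)cc(OC)cc1OC
F3 | step 3 | 1,3,5-tris(methoxymethoxy)benzene | COCOc1cc(OCOC)cc(OCOC)c1
F4 | step 3 | 2-iodo-1,3,5-tris(methoxymethoxy)benzene | COCOc1cc(OCOC)c(I)c(OCOC)c1
F5 | step 2 | 1,1-dibromotricos-1-ene | CCCCCCCCCCCCCCCCCCCCCC=C(Br)Br
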